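## Analysis of the target

Atoms are numbered C1–C27 in the order of the target SMILES. The target is a C25 diol on a 5-8-6-6 skeleton: ring A (cyclopentane C3, C4, C5, C7, C9), ring B (cyclooctene C2, C3, C9, C10, C12, C25, C26, C27), ring C (cyclohexane C12, C14, C15, C16, C24, C25) and ring D (cyclohexane C16, C18, C19, C20, C23, C24, gem-dimethyl at C20). It has eight stereocentres (5R, 7R, 9S, 10R, 12S, 16S, 24S, 25S) and one tetrasubstituted alkene, C2=C3, which is Z (C27 cis to C9), lies inside ring B and is exocyclic to ring A. On ring A the C5 hydroxyl is trans to the C7 methyl, while the C7 methyl and the C9–C10 bond are cis, the less stable arrangement. Rings C and D form a trans-decalin (C17 methyl anti to H24), and ring B is trans-fused to ring C (C13 methyl anti to H25, H24 anti to H25), so the two angular methyls are axial on opposite faces of ring C. Sensitive points are the allylic C9 methine (epimerisable whenever C10 is a carbonyl), the acid-sensitive tetrasubstituted alkene and the hindered C10 carbinol next to quaternary C12. The difficulty is the eight-membered ring flanked by two quaternary carbons (C12, C16) and the contiguous stereocentres C9, C10, C12, C25. The strategy rests on the C12–C25 bond, which belongs to both ring B and ring C: formed across the 12-membered ring C2, C3, C9, C10, C12, C14, C15, C16, C24, C25, C26, C27, it closes both rings and creates the C12 quaternary centre.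

## Retrosynthetic reasoning

**32 back to 28.** The two hydroxyls are carried as silyl ethers (31) and the C23 methylene as a ketone (28). The ketone is kept because it makes C25 a radical acceptor in the ring-forming step, and it is deleted afterwards through alcohol 29 and xanthate 30. A hydrazone-based reduction is avoided: C23 lies between quaternary C20 and the ring-fusion carbon C24, and condensation there is unreliable.

**28 to 27 (C12–C25).** Cutting this one bond opens rings B and C together and leaves a 12-membered ring with a C12 methylidene and a C24=C25 enone. The forward reaction turns the methylidene into a tertiary radical and adds it to C25, creating C12, C25 and C24. The enone in 27 must be Z (C26 syn to the C23 carbonyl). The tether forces attack on the enone face that carries C15, and only the Z isomer then places C26 anti to C16 (25S). The E isomer would give the C25 epimer.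

**27 to 25 (C10–C12).** The macrocycle is opened between the carbinol C10 and C12. The forward reaction is an intramolecular vinyl-chromium addition of the 2-iodoalkene to the C10 aldehyde of 25, giving alcohol 26. It forms the allylic alcohol and the methylidene together and closes a 12-membered ring, which is easier than an 8-membered one.

**25 to 20 + 14 (C24=C25).** The enone is cut into ring D ketone 20 and aldehyde 14. Ketone 20 can enolise only towards C24, so the aldol (21) and elimination (23) are regiochemically unambiguous. The Z geometry should be the stable one, because it keeps C26 away from quaternary C16. The primary silyl ether of 23 is then removed (24) and oxidised to 25.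

**20 to 15 (ring D).** C16 is the only stereocentre. It comes from a catalytic asymmetric conjugate addition to trimethylenone 17, which is made from 15 through 16 by two kinetic methylations. The silyl alkyne of 18 is unmasked (19) and converted into the 2-iodoalkene.

**14 to 9 (C26–C27).** The three-carbon aldehyde arm is cut at C26–C27. Reducing lactone 9 to lactol 10 exposes C27 as an aldehyde and frees O10 in the same operation. A two-carbon Wittig extension (11), saturation of the new disubstituted alkene (12), acetal hydrolysis (13) and silylation give 14.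

**9 to 5 (C2=C3 and the C7/C9 hydrogens).** The tetrasubstituted alkene is made inside a six-membered lactone (6 to 7), so C27 and C9 must be cis. The C7=C9 alkene of 8 is then hydrogenated under direction of the free C5 hydroxyl, which puts both new hydrogens on the oxygen face. This sets the trans O5/C7-methyl and the cis C7-methyl/C10 relationships in one step.

**5 to 1.** Enone 5 comes from 1 by hydroxymethylation at the alpha carbon (2), conjugate methylation with selenium trapping (3) and oxidative elimination, which regenerates the enone. The C5 stereocentre of 1 is kept throughout.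

## Alternatives that were turned down

**Alternative 1: allenic Pauson–Khand reaction.**
- Disconnection: C3–C9, C4–C5 and C5–C7, with C5 delivered as CO; rings A and B are built together on a finished C/D decalin carrying an allene and a methyl alkyne.
- Forward key step: [Rh(CO)2Cl]2 (monovalent rhodium) under CO engages the terminal allene π bond and the alkyne to give tetracyclic dienone A1.
- For: two rings and three bonds form in one catalytic step. The C2=C3 geometry comes for free, because C27 and C9 both lie in the new eight-membered ring. On this point it is stronger than the chosen route, which needs a temporary lactone.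
- Against: the [2+2+1] has to close an eight-membered ring through a tether interrupted by quaternary C12, outside the usual five- to seven-membered range. A1 has C5 as a ketone and C7=C9 as a tetrasubstituted enone, so C5, C7 and C9 must all be set afterwards on a rigid tetracycle by conjugate reduction, protonation and ketone reduction under substrate control only.
- Comparison: the chosen route sets the ring A stereocentres early on a small lactone by a directed hydrogenation and closes a 12-membered ring instead of an 8-membered one.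

**Alternative 2: 8-endo radical closure onto a dienone.**
- Disconnection: C26–C27 only.
- Forward key step: a primary C26 radical (iodide, (Me3Si)3SiH) adds 8-endo to C27 of a C10-keto dienone; protonation of the dienolate at C9 leaves the C2=C3 alkene and gives C10 ketone A2.
- For: no macrocycle and no C23 oxygen to delete, so the endgame is shorter than in the chosen route. The alkene geometry is again fixed by the ring, and protonation of C9 anti to the C7 methyl would give the required cis relationship.
- Against: an unstabilised primary radical closing an eight-membered ring competes poorly with reduction by the silane and with 1,5-hydrogen shifts. In A2, C9 is alpha to the C10 ketone and allylic, so epimerisation or alkene migration into conjugation is a standing risk. C10 must later be reduced next to quaternary C12 with substrate control only, and the C12 quaternary centre has to be built separately.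
- Comparison: the chosen route makes C12 and both rings in one step and never leaves C9 next to a ring ketone.

**Alternative 3: Wittig–Still ring expansion.**
- Disconnection: C9–C10, with C2=C3 formed in the same [2,3]-shift; ring B arises from a seven-membered ether bridging C2 and C10.
- Forward key step: tin–lithium exchange with BuLi gives a C10 carbanion that attacks C9 of the cyclopentenyl group on C2 while C2–O breaks, giving mono-silyl ether A3.
- For: A3 is one deprotection from the target. C9, C10 and the alkene arise in one concerted event with chirality transfer, and there is no ketone to delete. In endgame economy it is clearly stronger than the chosen route.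
- Against: the precursor needs a fully substituted ether carbon C2 and a configurationally defined stannyl ether at C10 inside an oxepane that already contains quaternary C12. The shift must deliver C10 to the cyclopentene face syn to the C7 methyl, and it competes with the [1,2]-shift and with elimination.
- Comparison: the chosen route starts from two simple fragments, sets each stereocentre by a well-understood element, and keeps its one high-risk event, with close precedent, to a late convergent step.

Key step: step 24

Remark: for the hindered 2-alkylidene ketone 23 the Z isomer (C26 syn to the C23 carbonyl, away from quaternary C16) is assumed to be the more stable one.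

## Route

Step 1
Reactants: 1 (R)-4-[(tert-butyldimethylsilyl)oxy]cyclopent-2-en-1-one
Product: 2 (R)-4-[(tert-butyldimethylsilyl)oxy]-2-(hydroxymethyl)cyclopent-2-en-1-one
Conditions: aq. HCHO (37%), imidazole, THF/H2O, rt
Reagents that add atoms: formaldehyde, C=O
Why: Morita–Baylis–Hillman hydroxymethylation of a cyclic enone installs C10 at the alpha carbon; the silyloxy stereocentre (future C5) is not involved.

Step 2
Reactants: 2 (R)-4-[(tert-butyldimethylsilyl)oxy]-2-(hydroxymethyl)cyclopent-2-en-1-one
Product: 3 (2S,3S,4R)-4-[(tert-butyldimethylsilyl)oxy]-2-(hydroxymethyl)-3-methyl-2-(phenylselanyl)cyclopentan-1-one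
Conditions: Me2CuLi (3 equiv), THF/Et2O, −78 °C; then PhSeBr, −78 → 0 °C
Reagents that add atoms: lithium dimethylcuprate, [Li+].C[Cu-]C; benzeneselenenyl bromide, Br[Se]c1ccccc1
Why: Cuprate conjugate addition anti to the silyloxy group, then selenenylation of the enolate anti to the new methyl (Reich sequence); both new stereocentres are erased in step 3, only the methyl carbon is kept.

Step 3
Reactants: 3 (2S,3S,4R)-4-[(tert-butyldimethylsilyl)oxy]-2-(hydroxymethyl)-3-methyl-2-(phenylselanyl)cyclopentan-1-one
Product: 5 (R)-4-[(tert-butyldimethylsilyl)oxy]-2-(hydroxymethyl)-3-methylcyclopent-2-en-1-one, via selenoxide 4 (not isolated)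
Conditions: H2O2 (30%), pyridine, CH2Cl2, 0 °C → rt
Reagents that add atoms: none
Why: Selenoxide syn-elimination; the ring hydrogen is cis to selenium, and elimination towards a carbinol carbon is disfavoured, so the tetrasubstituted enone should form.

Step 4
Reactants: 5 (R)-4-[(tert-butyldimethylsilyl)oxy]-2-(hydroxymethyl)-3-methylcyclopent-2-en-1-one
Product: 6 [(R)-3-[(tert-butyldimethylsilyl)oxy]-2-methyl-5-oxocyclopent-1-en-1-yl]methyl 2-(diethoxyphosphoryl)propanoate (both epimers at the phosphonate carbon)
Conditions: 2-(diethoxyphosphoryl)propanoic acid, DCC, DMAP (cat.), CH2Cl2, 0 °C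
Reagents that add atoms: 2-(diethoxyphosphoryl)propanoic acid, CCOP(=O)(OCC)C(C)C(O)=O
Why: Steglich esterification of the primary alcohol tethers the C27–C2–C1 unit to O10.

Step 5
Reactants: 6 [(R)-3-[(tert-butyldimethylsilyl)oxy]-2-methyl-5-oxocyclopent-1-en-1-yl]methyl 2-(diethoxyphosphoryl)propanoate
Product: 7 (R)-6-[(tert-butyldimethylsilyl)oxy]-4,7-dimethyl-5,6-dihydrocyclopenta[c]pyran-3(1H)-one
Conditions: LiCl, iPr2NEt, MeCN, rt
Reagents that add atoms: none
Why: Intramolecular Horner–Wadsworth–Emmons reaction under Masamune–Roush conditions makes the C2=C3 alkene inside a six-membered lactone, so C27 is necessarily cis to C9; the beta carbon of the enone is fully substituted, which disfavours conjugate addition.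

Step 6
Reactants: 7 (R)-6-[(tert-butyldimethylsilyl)oxy]-4,7-dimethyl-5,6-dihydrocyclopenta[c]pyran-3(1H)-one
Product: 8 (R)-6-hydroxy-4,7-dimethyl-5,6-dihydrocyclopenta[c]pyran-3(1H)-one
Conditions: HF·pyridine, pyridine, THF, 0 °C → rt
Reagents that add atoms: none
Why: Buffered fluoride cleavage of the silyl ether frees the C5 hydroxyl needed to direct the hydrogenation.

Step 7
Reactants: 8 (R)-6-hydroxy-4,7-dimethyl-5,6-dihydrocyclopenta[c]pyran-3(1H)-one
Product: 9 (6R,7R,7aS)-6-hydroxy-4,7-dimethyl-5,6,7,7a-tetrahydrocyclopenta[c]pyran-3(1H)-one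
Conditions: [Ir(cod)(PCy3)(py)]PF6 (5 mol%), H2 (1 atm), CH2Cl2, rt
Reagents that add atoms: none
Why: Hydroxyl-directed hydrogenation of a tetrasubstituted cyclic allylic alcohol: iridium bound to the C5 hydroxyl delivers both hydrogens to C7 and C9 from the oxygen face, so the C7 methyl and C10 end up cis to each other and trans to the hydroxyl; the remote ester-conjugated C2=C3 alkene has no directing group and should be left.

Step 8
Reactants: 9 (6R,7R,7aS)-6-hydroxy-4,7-dimethyl-5,6,7,7a-tetrahydrocyclopenta[c]pyran-3(1H)-one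
Product: 10 (6R,7R,7aS)-4,7-dimethyl-1,3,5,6,7,7a-hexahydrocyclopenta[c]pyran-3,6-diol (both anomers)
Conditions: iBu2AlH (2.2 equiv), CH2Cl2, −78 °C
Reagents that add atoms: none
Why: Partial reduction of the unsaturated lactone to the lactol at low temperature; the stable tetrahedral aluminate prevents over-reduction.

Step 9
Reactants: 10 (6R,7R,7aS)-4,7-dimethyl-1,3,5,6,7,7a-hexahydrocyclopenta[c]pyran-3,6-diol
Product: 11 (1R,2R,3S,4Z)-4-[4-(1,3-dioxolan-2-yl)but-3-en-2-ylidene]-3-(hydroxymethyl)-2-methylcyclopentan-1-ol (both isomers at the disubstituted alkene)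
Conditions: (1,3-dioxolan-2-ylmethyl)triphenylphosphonium bromide, KOtBu (4 equiv), THF, 0 °C → rt
Reagents that add atoms: (1,3-dioxolan-2-ylmethyl)triphenylphosphonium bromide, [Br-].C(C1OCCO1)[P+](c1ccccc1)(c1ccccc1)c1ccccc1
Why: Wittig olefination of the open hydroxy-enal form of the lactol adds C26 and C25 and frees O10; the tetrasubstituted alkene keeps the Z geometry inherited from the ring, and the geometry of the new alkene does not matter.

Step 10
Reactants: 11 (1R,2R,3S,4Z)-4-[4-(1,3-dioxolan-2-yl)but-3-en-2-ylidene]-3-(hydroxymethyl)-2-methylcyclopentan-1-ol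
Product: 12 (1R,2R,3S,4Z)-4-[4-(1,3-dioxolan-2-yl)butan-2-ylidene]-3-(hydroxymethyl)-2-methylcyclopentan-1-ol
Conditions: TsNHNH2, NaOAc, DME/H2O, 85 °C
Reagents that add atoms: none
Why: Diimide reduction is selective for the disubstituted alkene and does not touch the tetrasubstituted one.

Step 11
Reactants: 12 (1R,2R,3S,4Z)-4-[4-(1,3-dioxolan-2-yl)butan-2-ylidene]-3-(hydroxymethyl)-2-methylcyclopentan-1-ol
Product: 13 (Z)-4-[(2S,3R,4R)-4-hydroxy-2-(hydroxymethyl)-3-methylcyclopentylidene]pentanal
Conditions: 1 M HCl, THF, 0 °C → rt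
Reagents that add atoms: water, O
Why: Acid hydrolysis of the dioxolane, run before silylation so that no silyl ether is exposed to acid.

Step 12
Reactants: 13 (Z)-4-[(2S,3R,4R)-4-hydroxy-2-(hydroxymethyl)-3-methylcyclopentylidene]pentanal
Product: 14 (Z)-4-[(2S,3R,4R)-4-[(tert-butyldimethylsilyl)oxy]-2-{[(tert-butyldimethylsilyl)oxy]methyl}-3-methylcyclopentylidene]pentanal
Conditions: TBSCl, imidazole, DMF, rt
Reagents that add atoms: tert-butyldimethylsilyl chloride, CC(C)(C)[Si](C)(C)Cl
Why: Silylation of both hydroxyls; the primary silyl ether at O10 can later be removed selectively in the presence of the secondary one at O5.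

Step 13
Reactants: 15 3-methylcyclohex-2-en-1-one
Product: 16 3,6-dimethylcyclohex-2-en-1-one (racemic)
Conditions: LDA, THF, −78 °C; MeI, −78 → 0 °C
Reagents that add atoms: iodomethane, CI
Why: Kinetic deprotonation gives the cross-conjugated enolate, which is alkylated at C6.

Step 14
Reactants: 16 3,6-dimethylcyclohex-2-en-1-one
Product: 17 3,6,6-trimethylcyclohex-2-en-1-one
Conditions: LDA, THF, −78 °C; MeI, DMPU, −78 °C → rt
Reagents that add atoms: iodomethane, CI
Why: Second kinetic enolate alkylation at the same carbon completes the gem-dimethyl group (C20).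

Step 15
Reactants: 17 3,6,6-trimethylcyclohex-2-en-1-one
Product: 18 (S)-2,2,5-trimethyl-5-[4-(trimethylsilyl)but-3-yn-1-yl]cyclohexan-1-one
Conditions: 4-(Me3Si)but-3-ynylMgBr (from the bromide and Mg), Cu(OTf)2 (3 mol%), chiral 4,5-diphenylimidazolinium chloride (4 mol%), Et2O, 0 °C
Reagents that add atoms: [4-(trimethylsilyl)but-3-yn-1-yl]magnesium bromide, C[Si](C)(C)C#CCC[Mg]Br
Why: Copper–carbene-catalysed asymmetric conjugate addition of a Grignard reagent to a 3-methylcyclohexenone builds quaternary C16; the ligand antipode is chosen to deliver the chain to the enone face that gives 18, and the gem-dimethyl group is remote from the beta carbon.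

Step 16
Reactants: 18 (S)-2,2,5-trimethyl-5-[4-(trimethylsilyl)but-3-yn-1-yl]cyclohexan-1-one
Product: 19 (R)-5-(but-3-yn-1-yl)-2,2,5-trimethylcyclohexan-1-one (same spatial arrangement; the descriptor changes with the substituent)
Conditions: K2CO3, MeOH, rt
Reagents that add atoms: none
Why: Methanolysis of the alkynylsilane gives the terminal alkyne.

Step 17
Reactants: 19 (R)-5-(but-3-yn-1-yl)-2,2,5-trimethylcyclohexan-1-one
Product: 20 (S)-5-(3-iodobut-3-en-1-yl)-2,2,5-trimethylcyclohexan-1-one
Conditions: NaI, TMSCl, H2O (0.5 equiv), MeCN, rt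
Reagents that add atoms: sodium iodide, [Na+].[I-]
Why: Markovnikov hydroiodination of the terminal alkyne with HI generated in the flask gives the 2-iodoalkene (C12, C13); the hindered ketone is inert.

Step 18
Reactants: 20 (S)-5-(3-iodobut-3-en-1-yl)-2,2,5-trimethylcyclohexan-1-one; 14 (Z)-4-[(2S,3R,4R)-4-[(tert-butyldimethylsilyl)oxy]-2-{[(tert-butyldimethylsilyl)oxy]methyl}-3-methylcyclopentylidene]pentanal
Product: 21 (5S)-6-{(4Z)-1-hydroxy-4-[(2S,3R,4R)-4-[(tert-butyldimethylsilyl)oxy]-2-{[(tert-butyldimethylsilyl)oxy]methyl}-3-methylcyclopentylidene]pentyl}-5-(3-iodobut-3-en-1-yl)-2,2,5-trimethylcyclohexan-1-one (diastereomers at C24 and C25)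
Conditions: LDA, THF, −78 °C (20); then 14, −78 °C
Reagents that add atoms: none
Why: Lithium enolate aldol addition; 20 can enolise only towards C24, and the two new stereocentres are removed in step 19.

Step 19
Reactants: 21 aldol adduct (diastereomers at C24 and C25)
Product: 23 (5S,6Z)-6-{(4Z)-4-[(2S,3R,4R)-4-[(tert-butyldimethylsilyl)oxy]-2-{[(tert-butyldimethylsilyl)oxy]methyl}-3-methylcyclopentylidene]pentylidene}-5-(3-iodobut-3-en-1-yl)-2,2,5-trimethylcyclohexan-1-one, via mesylate 22 (not isolated)
Conditions: MsCl, Et3N, CH2Cl2, 0 °C; then DBU, 0 °C → rt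
Reagents that add atoms: none
Why: Mesylation and E1cB elimination give the enone; the Z isomer keeps C26 away from quaternary C16 and should therefore be both the faster-formed and the more stable isomer.

Step 20
Reactants: 23 Z-enone bis-silyl ether
Product: 24 (5S,6Z)-6-{(4Z)-4-[(2S,3R,4R)-4-[(tert-butyldimethylsilyl)oxy]-2-(hydroxymethyl)-3-methylcyclopentylidene]pentylidene}-5-(3-iodobut-3-en-1-yl)-2,2,5-trimethylcyclohexan-1-one
Conditions: HF·pyridine, pyridine, THF, 0 °C
Reagents that add atoms: none
Why: Selective cleavage of the primary silyl ether in the presence of the secondary one.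

Step 21
Reactants: 24 primary alcohol
Product: 25 (1S,2R,3R,5Z)-3-[(tert-butyldimethylsilyl)oxy]-5-{(5Z)-5-[(6S)-6-(3-iodobut-3-en-1-yl)-3,3,6-trimethyl-2-oxocyclohexylidene]pentan-2-ylidene}-2-methylcyclopentane-1-carbaldehyde
Conditions: Dess–Martin periodinane, NaHCO3, CH2Cl2, 0 °C → rt
Reagents that add atoms: none
Why: Buffered Dess–Martin oxidation gives the C10 aldehyde under near-neutral conditions, so the allylic C9 stereocentre should survive; the aldehyde is used at once.

Step 22
Reactants: 25 iodo aldehyde
Product: 26 macrocyclic allylic alcohol (2Z,24Z,5R,7R,9S,10R,16R): 12-membered ring C2, C3, C9, C10, C12, C14, C15, C16, C24, C25, C26, C27 with 10-OH, C12 methylidene, 5-OTBS and C23 ketone (C16 has the spatial arrangement of the target; the descriptor changes with the carbonyl)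
Conditions: CrCl2 (8 equiv), NiCl2 (2 mol%), DMSO/THF, rt, 2 mM
Reagents that add atoms: none
Why: Nozaki–Hiyama–Kishi macrocyclisation of the 2-iodoalkene onto the aldehyde forms C10–C12; Felkin–Anh addition anti to the alkenyl carbon C3, with the nucleophile passing the C9 hydrogen, predicts 10R, and enone, silyl ether and alkenes tolerate divalent chromium.

Step 23
Reactants: 26 macrocyclic allylic alcohol
Product: 27 macrocyclic bis-silyl ether (2Z,24Z,5R,7R,9S,10R,16R): the 5,10-bis-O-tert-butyldimethylsilyl 12-membered enone with C12 methylidene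
Conditions: TBSOTf, 2,6-lutidine, CH2Cl2, −78 → 0 °C
Reagents that add atoms: tert-butyldimethylsilyl trifluoromethanesulfonate, CC(C)(C)[Si](C)(C)OS(=O)(=O)C(F)(F)F
Why: Silylation of the hindered secondary allylic alcohol with the silyl triflate protects O10 for the radical step.

Step 24
Reactants: 27 macrocyclic bis-silyl ether
Product: 28 tetracyclic C23 ketone (2Z,5R,7R,9S,10R,12S,16R,24S,25S), 5,10-bis-O-tert-butyldimethylsilyl ether
Conditions: Fe(acac)3 (0.5 equiv), PhSiH3 (2.5 equiv), EtOH/(CH2OH)2 5:1, 60 °C, 5 mM
Reagents that add atoms: none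
Why: An iron hydride formed from Fe(acac)3 and PhSiH3 transfers a hydrogen atom to the terminal carbon of the C12 methylidene, giving the C13 methyl and a tertiary C12 radical; this adds to C25, the beta carbon of the enone, and the resulting C24 radical is reduced by divalent iron to the enolate and protonated by ethanol. The closest known reaction type is the iron-mediated reductive olefin–enone coupling (hydrogen-atom-transfer Giese reaction) used to make quaternary carbons, run here transannularly. Ring C closes 6-endo-trig, since 5-exo attack at C24 would build a quaternary carbon next to C16 and give an unstabilised radical; ring B forms as the remainder of the 12-membered ring, so no eight-membered transition state is needed. C25 is controlled by the tether and the enone geometry: the radical can reach only the enone face bearing C15 (anti to the C17 methyl), and with the Z enone this leaves C26 anti to C16 (equatorial, 25S). C12 is controlled by a chair-like transition state with the larger C10 branch equatorial and the new methyl axial, which gives the trans B/C fusion (12S). C24 is set by protonation alpha to the ketone, which is reversible and should settle on the trans C/D fusion with H24 anti to H25. The step needs chemoselective hydrogen-atom transfer: the 1,1-disubstituted alkene is the only good acceptor, because the tetrasubstituted C2=C3 alkene is too hindered and the enone too electron-poor, and high dilution limits reduction of the radical before it cyclises.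

Step 25
Reactants: 28 tetracyclic C23 ketone
Product: 29 tetracyclic C23 alcohol (2Z,5R,7R,9S,10R,12S,16S,24S,25S; both C23 epimers), 5,10-bis-O-tert-butyldimethylsilyl ether
Conditions: LiAlH4, Et2O, 0 °C → rt
Reagents that add atoms: none
Why: Hydride reduction of the hindered ketone; the configuration at C23 is irrelevant because the oxygen is removed.

Step 26
Reactants: 29 tetracyclic C23 alcohol
Product: 30 O-(C23) S-methyl xanthate of 29
Conditions: NaH, imidazole (cat.), THF, 0 °C → rt; CS2; then MeI
Reagents that add atoms: carbon disulfide, S=C=S; iodomethane, CI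
Why: Xanthate formation through the alkoxide, the standard activation of a hindered secondary alcohol for radical deoxygenation.

Step 27
Reactants: 30 xanthate
Product: 31 5,10-bis-O-tert-butyldimethylsilyl ether of the target (2Z,5R,7R,9S,10R,12S,16S,24S,25S)
Conditions: Bu3SnH, AIBN, toluene, 110 °C
Reagents that add atoms: none
Why: Barton–McCombie deoxygenation; the secondary C23 radical has no alkene within reach and is reduced to the methylene.

Step 28
Reactants: 31 bis-silyl ether
Product: 32 CNP0213887.1, the (2Z,5R,7R,9S,10R,12S,16S,24S,25S) 5-8-6-6 tetracyclic 5,10-diol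
Conditions: TBAF, THF, 60 °C
Reagents that add atoms: none
Why: Fluoride cleavage of both silyl ethers; heating is needed for the O10 ether next to quaternary C12, and basic conditions spare the tetrasubstituted alkene.

## Compound list

1 | (R)-4-[(tert-butyldimethylsilyl)oxy]cyclopent-2-en-1-one | O=C1C=C[C@H](O[Si](C)(C)C(C)(C)C)C1 | starting material
2 | (R)-4-[(tert-butyldimethylsilyl)oxy]-2-(hydroxymethyl)cyclopent-2-en-1-one | O=C1C[C@@H](O[Si](C)(C)C(C)(C)C)C=C1CO | intermediate
3 | (2S,3S,4R)-4-[(tert-butyldimethylsilyl)oxy]-2-(hydroxymethyl)-3-methyl-2-(phenylselanyl)cyclopentan-1-one | O=C1C[C@@H](O[Si](C)(C)C(C)(C)C)[C@H](C)[C@@]1(CO)[Se]c1ccccc1 | intermediate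
4 | selenoxide of 3 (both configurations at selenium) | O=C1C[C@@H](O[Si](C)(C)C(C)(C)C)[C@H](C)[C@@]1(CO)[Se](=O)c1ccccc1 | intermediate
5 | (R)-4-[(tert-butyldimethylsilyl)oxy]-2-(hydroxymethyl)-3-methylcyclopent-2-en-1-one | O=C1C[C@@H](O[Si](C)(C)C(C)(C)C)C(C)=C1CO | intermediate
6 | [(R)-3-[(tert-butyldimethylsilyl)oxy]-2-methyl-5-oxocyclopent-1-en-1-yl]methyl 2-(diethoxyphosphoryl)propanoate (epimers at the phosphonate carbon) | O=C1C[C@@H](O[Si](C)(C)C(C)(C)C)C(C)=C1COC(=O)C(C)P(=O)(OCC)OCC | intermediate
7 | (R)-6-[(tert-butyldimethylsilyl)oxy]-4,7-dimethyl-5,6-dihydrocyclopenta[c]pyran-3(1H)-one | CC1=C2C[C@@H](O[Si](C)(C)C(C)(C)C)C(C)=C2COC1=O | intermediate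
8 | (R)-6-hydroxy-4,7-dimethyl-5,6-dihydrocyclopenta[c]pyran-3(1H)-one | CC1=C2C[C@@H](O)C(C)=C2COC1=O | intermediate
9 | (6R,7R,7aS)-6-hydroxy-4,7-dimethyl-5,6,7,7a-tetrahydrocyclopenta[c]pyran-3(1H)-one | CC1=C2C[C@@H](O)[C@H](C)[C@@H]2COC1=O | intermediate
10 | (6R,7R,7aS)-4,7-dimethyl-1,3,5,6,7,7a-hexahydrocyclopenta[c]pyran-3,6-diol (both anomers) | CC1=C2C[C@@H](O)[C@H](C)[C@@H]2COC1O | intermediate
11 | (1R,2R,3S,4Z)-4-[4-(1,3-dioxolan-2-yl)but-3-en-2-ylidene]-3-(hydroxymethyl)-2-methylcyclopentan-1-ol (both isomers at the disubstituted alkene) | C/C(C=CC1OCCO1)=C2\C[C@@H](O)[C@H](C)[C@@H]2CO | intermediate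
12 | (1R,2R,3S,4Z)-4-[4-(1,3-dioxolan-2-yl)butan-2-ylidene]-3-(hydroxymethyl)-2-methylcyclopentan-1-ol | C/C(CCC1OCCO1)=C2\C[C@@H](O)[C@H](C)[C@@H]2CO | intermediate
13 | (Z)-4-[(2S,3R,4R)-4-hydroxy-2-(hydroxymethyl)-3-methylcyclopentylidene]pentanal | C/C(CCC=O)=C2\C[C@@H](O)[C@H](C)[C@@H]2CO | intermediate
14 | (Z)-4-[(2S,3R,4R)-4-[(tert-butyldimethylsilyl)oxy]-2-{[(tert-butyldimethylsilyl)oxy]methyl}-3-methylcyclopentylidene]pentanal | C/C(CCC=O)=C2\C[C@@H](O[Si](C)(C)C(C)(C)C)[C@H](C)[C@@H]2CO[Si](C)(C)C(C)(C)C | intermediate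
15 | 3-methylcyclohex-2-en-1-one | CC1=CC(=O)CCC1 | starting material
16 | 3,6-dimethylcyclohex-2-en-1-one (racemic) | CC1=CC(=O)C(C)CC1 | intermediate
17 | 3,6,6-trimethylcyclohex-2-en-1-one | CC1=CC(=O)C(C)(C)CC1 | intermediate
18 | (S)-2,2,5-trimethyl-5-[4-(trimethylsilyl)but-3-yn-1-yl]cyclohexan-1-one | C[Si](C)(C)C#CCC[C@]1(C)CCC(C)(C)C(=O)C1 | intermediate
19 | (R)-5-(but-3-yn-1-yl)-2,2,5-trimethylcyclohexan-1-one | C#CCC[C@]1(C)CCC(C)(C)C(=O)C1 | intermediate
20 | (S)-5-(3-iodobut-3-en-1-yl)-2,2,5-trimethylcyclohexan-1-one | C=C(I)CC[C@]1(C)CCC(C)(C)C(=O)C1 | intermediate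
21 | (5S)-6-{(4Z)-1-hydroxy-4-[(2S,3R,4R)-4-[(tert-butyldimethylsilyl)oxy]-2-{[(tert-butyldimethylsilyl)oxy]methyl}-3-methylcyclopentylidene]pentyl}-5-(3-iodobut-3-en-1-yl)-2,2,5-trimethylcyclohexan-1-one (diastereomers at C24 and C25) | C=C(I)CC[C@]1(C)CCC(C)(C)C(=O)C1C(O)CC/C(C)=C2/C[C@@H](O[Si](C)(C)C(C)(C)C)[C@H](C)[C@@H]2CO[Si](C)(C)C(C)(C)C | intermediate
22 | methanesulfonate of 21 | C=C(I)CC[C@]1(C)CCC(C)(C)C(=O)C1C(OS(C)(=O)=O)CC/C(C)=C2/C[C@@H](O[Si](C)(C)C(C)(C)C)[C@H](C)[C@@H]2CO[Si](C)(C)C(C)(C)C | intermediate
23 | (5S,6Z)-6-{(4Z)-4-[(2S,3R,4R)-4-[(tert-butyldimethylsilyl)oxy]-2-{[(tert-butyldimethylsilyl)oxy]methyl}-3-methylcyclopentylidene]pentylidene}-5-(3-iodobut-3-en-1-yl)-2,2,5-trimethylcyclohexan-1-one | C=C(I)CC[C@]1(C)CCC(C)(C)C(=O)/C1=C\CC/C(C)=C2/C[C@@H](O[Si](C)(C)C(C)(C)C)[C@H](C)[C@@H]2CO[Si](C)(C)C(C)(C)C | intermediate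
24 | (5S,6Z)-6-{(4Z)-4-[(2S,3R,4R)-4-[(tert-butyldimethylsilyl)oxy]-2-(hydroxymethyl)-3-methylcyclopentylidene]pentylidene}-5-(3-iodobut-3-en-1-yl)-2,2,5-trimethylcyclohexan-1-one | C=C(I)CC[C@]1(C)CCC(C)(C)C(=O)/C1=C\CC/C(C)=C2/C[C@@H](O[Si](C)(C)C(C)(C)C)[C@H](C)[C@@H]2CO | intermediate
25 | (1S,2R,3R,5Z)-3-[(tert-butyldimethylsilyl)oxy]-5-{(5Z)-5-[(6S)-6-(3-iodobut-3-en-1-yl)-3,3,6-trimethyl-2-oxocyclohexylidene]pentan-2-ylidene}-2-methylcyclopentane-1-carbaldehyde | C=C(I)CC[C@]1(C)CCC(C)(C)C(=O)/C1=C\CC/C(C)=C2/C[C@@H](O[Si](C)(C)C(C)(C)C)[C@H](C)[C@@H]2C=O | intermediate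
26 | macrocyclic allylic alcohol (2Z,24Z,5R,7R,9S,10R,16R): 12-membered enone with 10-OH, C12 methylidene, 5-OTBS, rings A and D attached | C/C1=C2\C[C@@H](O[Si](C)(C)C(C)(C)C)[C@H](C)[C@@H]2[C@@H](O)C(=C)CC[C@]3(C)CCC(C)(C)C(=O)/C3=C\CC1 | intermediate
27 | macrocyclic bis-silyl ether (2Z,24Z,5R,7R,9S,10R,16R): 10-O-tert-butyldimethylsilyl ether of 26 | C/C1=C2\C[C@@H](O[Si](C)(C)C(C)(C)C)[C@H](C)[C@@H]2[C@@H](O[Si](C)(C)C(C)(C)C)C(=C)CC[C@]3(C)CCC(C)(C)C(=O)/C3=C\CC1 | intermediate
28 | tetracyclic C23 ketone (2Z,5R,7R,9S,10R,12S,16R,24S,25S), 5,10-bis-O-tert-butyldimethylsilyl ether | C/C1=C2\C[C@@H](O[Si](C)(C)C(C)(C)C)[C@H](C)[C@@H]2[C@@H](O[Si](C)(C)C(C)(C)C)[C@@]2(C)CC[C@]3(C)CCC(C)(C)C(=O)[C@H]3[C@@H]2CC1 | intermediate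
29 | tetracyclic C23 alcohol (both C23 epimers), 5,10-bis-O-tert-butyldimethylsilyl ether | C/C1=C2\C[C@@H](O[Si](C)(C)C(C)(C)C)[C@H](C)[C@@H]2[C@@H](O[Si](C)(C)C(C)(C)C)[C@@]2(C)CC[C@]3(C)CCC(C)(C)C(O)[C@H]3[C@@H]2CC1 | intermediate
30 | O-(C23) S-methyl xanthate of 29 | C/C1=C2\C[C@@H](O[Si](C)(C)C(C)(C)C)[C@H](C)[C@@H]2[C@@H](O[Si](C)(C)C(C)(C)C)[C@@]2(C)CC[C@]3(C)CCC(C)(C)C(OC(=S)SC)[C@H]3[C@@H]2CC1 | intermediate
31 | 5,10-bis-O-tert-butyldimethylsilyl ether of the target | C/C1=C2\C[C@@H](O[Si](C)(C)C(C)(C)C)[C@H](C)[C@@H]2[C@@H](O[Si](C)(C)C(C)(C)C)[C@@]2(C)CC[C@]3(C)CCC(C)(C)C[C@H]3[C@@H]2CC1 | intermediate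
32 | CNP0213887.1, (2Z,5R,7R,9S,10R,12S,16S,24S,25S)-diol | C/C1=C2\C[C@@H](O)[C@H](C)[C@@H]2[C@@H](O)[C@@]2(C)CC[C@]3(C)CCC(C)(C)C[C@H]3[C@@H]2CC1 | target

## Step count and risks

Total: 28 steps. Longest linear sequence: 23 steps (steps 1–12 and 18–28, from 1). The ring D branch (steps 13–17) has 5 steps.

**Step 24 (key step).** The most likely failure is reduction of the C12 radical by a second hydrogen-atom transfer before it crosses the ring, which would simply hydrogenate the methylidene. The second risk is poor control at C12 if the macrocycle prefers a conformation with the C10 branch axial. Incomplete equilibration at C24 would show as a cis C/D ketone and can be corrected with base. Fallback, from 27 back to 28: the radical is generated without a hydride donor. Hydration of the methylidene (Co(acac)2, PhSiH3, O2) gives tertiary alcohol F1. Acylation with methyl chlorooxoacetate gives methyl oxalate F2, and CsOH gives caesium oxalate F3. Visible-light photoredox decarboxylation with Ir[dF(CF3)ppy]2(dtbbpy)PF6 (trivalent iridium) then releases the same C12 radical, which can only add to the enone or return; the enolate is protonated to 28.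

**Step 22.** Facial selectivity at C10 may be poor, because C3 and C7 are of similar size and the macrocycle adds its own bias. Aldehyde 25 may also epimerise at C9 before it cyclises. Fallback, from 25 back to 26: if the cyclisation gives mainly the 10-epimer F4, a Mitsunobu reaction with 4-nitrobenzoic acid (PPh3, DIAD) inverts C10 to 4-nitrobenzoate F5, and K2CO3 in MeOH releases 26. The configuration then comes from a stereospecific inversion and not from the addition.

**Step 19.** The elimination may give some E enone, or the alkene may drift out of conjugation under base. Fallback, from 21 back to 23: the E-enone F6 is separated and isomerised photochemically (365 nm, thioxanthone as sensitiser) to a mixture enriched in the Z isomer 23. This does not depend on which isomer is more stable.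

**Step 7.** The diene of 8 could take up hydrogen in a 1,4 sense, moving the alkene to C3=C9 and losing the geometry lock. The electron-poor tetrasubstituted alkene could also react too slowly for the catalyst lifetime. Fallback, from 6 back to 9: the hydrogenation is done before the lactone exists. Reduction of 6 with NaBH4 and CeCl3 gives allylic alcohol F7 (hydroxyl cis to the silyloxy group). Its hydroxyl directs [Ir(cod)(PCy3)(py)]PF6 and H2 onto a simple cyclopentenol to give saturated alcohol F8. Dess–Martin oxidation gives ketone F9, and LiCl with iPr2NEt closes silyl lactone F10. HF·pyridine then gives 9.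

**Step 15.** The enantioselectivity of the Grignard addition to the trisubstituted enone 17 with an unbranched chain may be insufficient. Fallback, from 15 back to 18: the same copper-catalysed addition is run on 15 itself, the best-precedented substrate, to give ketone F11. Two kinetic methylations (LDA, MeI) at the less hindered alpha carbon, through monomethyl ketone F12, then give 18.

## Further compounds

F1 | step 24 | C12 tertiary alcohol from hydration of 27 (both C12 epimers) | C/C1=C2\C[C@@H](O[Si](C)(C)C(C)(C)C)[C@H](C)[C@@H]2[C@@H](O[Si](C)(C)C(C)(C)C)C(C)(O)CC[C@]3(C)CCC(C)(C)C(=O)/C3=C\CC1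
F2 | step 24 | methyl oxalate of F1 | C/C1=C2\C[C@@H](O[Si](C)(C)C(C)(C)C)[C@H](C)[C@@H]2[C@@H](O[Si](C)(C)C(C)(C)C)C(C)(OC(=O)C(=O)OC)CC[C@]3(C)CCC(C)(C)C(=O)/C3=C\CC1
F3 | step 24 | caesium oxalate of F1 | C/C1=C2\C[C@@H](O[Si](C)(C)C(C)(C)C)[C@H](C)[C@@H]2[C@@H](O[Si](C)(C)C(C)(C)C)C(C)(OC(=O)C(=O)[O-])CC[C@]3(C)CCC(C)(C)C(=O)/C3=C\CC1.[Cs+]
F4 | step 22 | 10-epimer (10S) of 26 | C/C1=C2\C[C@@H](O[Si](C)(C)C(C)(C)C)[C@H](C)[C@@H]2[C@H](O)C(=C)CC[C@]3(C)CCC(C)(C)C(=O)/C3=C\CC1
F5 | step 22 | 4-nitrobenzoate of 26 (10R) | C/C1=C2\C[C@@H](O[Si](C)(C)C(C)(C)C)[C@H](C)[C@@H]2[C@@H](OC(=O)c4ccc(cc4)[N+](=O)[O-])C(=C)CC[C@]3(C)CCC(C)(C)C(=O)/C3=C\CC1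
F6 | step 19 | (6E)-isomer of 23 | C=C(I)CC[C@]1(C)CCC(C)(C)C(=O)/C1=C/CC/C(C)=C2/C[C@@H](O[Si](C)(C)C(C)(C)C)[C@H](C)[C@@H]2CO[Si](C)(C)C(C)(C)C
F7 | step 7 | [(3R,5S)-3-[(tert-butyldimethylsilyl)oxy]-5-hydroxy-2-methylcyclopent-1-en-1-yl]methyl 2-(diethoxyphosphoryl)propanoate | O[C@H]1C[C@@H](O[Si](C)(C)C(C)(C)C)C(C)=C1COC(=O)C(C)P(=O)(OCC)OCC
F8 | step 7 | [(1R,2R,3R,5S)-3-[(tert-butyldimethylsilyl)oxy]-5-hydroxy-2-methylcyclopentyl]methyl 2-(diethoxyphosphoryl)propanoate | O[C@H]1C[C@@H](O[Si](C)(C)C(C)(C)C)[C@H](C)[C@@H]1COC(=O)C(C)P(=O)(OCC)OCC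
F9 | step 7 | [(1R,2R,3R)-3-[(tert-butyldimethylsilyl)oxy]-2-methyl-5-oxocyclopentyl]methyl 2-(diethoxyphosphoryl)propanoate | O=C1C[C@@H](O[Si](C)(C)C(C)(C)C)[C@H](C)[C@@H]1COC(=O)C(C)P(=O)(OCC)OCC
F10 | step 7 | (6R,7R,7aS)-6-[(tert-butyldimethylsilyl)oxy]-4,7-dimethyl-5,6,7,7a-tetrahydrocyclopenta[c]pyran-3(1H)-one | CC1=C2C[C@@H](O[Si](C)(C)C(C)(C)C)[C@H](C)[C@@H]2COC1=O
F11 | step 15 | (S)-3-methyl-3-[4-(trimethylsilyl)but-3-yn-1-yl]cyclohexan-1-one | C[Si](C)(C)C#CCC[C@]1(C)CCCC(=O)C1
F12 | step 15 | (5S)-2,5-dimethyl-5-[4-(trimethylsilyl)but-3-yn-1-yl]cyclohexan-1-one (both C2 epimers) | C[Si](C)(C)C#CCC[C@]1(C)CCC(C)C(=O)C1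
A1 | alternative 1 | tetracyclic cross-ring dienone | C/C1=C2\CC(=O)C(C)=C2[C@@H](O[Si](C)(C)C(C)(C)C)[C@@]2(C)CC[C@]3(C)CCC(C)(C)C[C@H]3[C@@H]2CC1
A2 | alternative 2 | tetracyclic C10 ketone with the C2=C3 alkene | C/C1=C2\C[C@@H](O[Si](C)(C)C(C)(C)C)[C@H](C)[C@@H]2C(=O)[C@@]2(C)CC[C@]3(C)CCC(C)(C)C[C@H]3[C@@H]2CC1
A3 | alternative 3 | target skeleton with O6 silylated | C/C1=C2\C[C@@H](O[Si](C)(C)C(C)(C)C)[C@H](C)[C@@H]2[C@@H](O)[C@@]2(C)CC[C@]3(C)CCC(C)(C)C[C@H]3[C@@H]2CC1
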